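## The problem

Target 29 is a 2,3,4-trisubstituted tetrahydrofuran lignan ester. The ring is numbered O1, C2 (4-hydroxy-3,5-dimethoxyphenyl, "syringyl"), C3 (bearing C9H2–O–feruloyl), C4 (bearing C7'H2–guaiacyl) and C5H2, with configuration 2S,3R,4R. The ring is monocyclic, so no ring fusion relays stereochemistry, and each of C2, C3 and C4 carries a different carbon appendage. The C3 and C4 substituents are cis and the C2 aryl group is trans to both. The C3/C4 cis pair cannot be corrected later and must be made under kinetic control. C2 is benzylic and oxygen-bound, can be epimerised through its cation, and can therefore be left to the thermodynamic influence of the C3/C4 pair, but it cannot control them. Fragile elements are the E-cinnamate ester (base, nucleophiles, hydrogenation), three phenols (oxidants) and the electron-rich benzylic ether C2–O1, which ionises in acid and can then be trapped by C6' of the guaiacyl ring. The ferulate must therefore arrive last, and the phenol protection must fall under near-neutral, non-reductive conditions. The enabling feature is that deleting C2 leaves O1, C3, C4 and C5 as an oxetane with cis substituents on its two stereocentres. The syringyl carbon can be inserted into the O1–C3 bond as a carbene, and the cis-oxetane maps onto a syn-aldol adduct.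

## Retrosynthesis

**29 ⇒ 28 ⇒ 24 + 27 (C9–O acyl bond, three O–Si bonds).** The ester is cut first so that the cinnamate never meets a carbene, a radical, a Lewis acid or DDQ. All three phenols carry triisopropylsilyl groups, so one buffered fluoride step finishes the synthesis. The precursors are alcohol 24 and O-silyl ferulic acid 27, which comes in one step from ferulic acid 25. The forward reactions are an ordinary carbodiimide acylation of a primary alcohol and a desilylation that must not generate free phenoxide next to the ester.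

**24 ⇒ 23 ⇒ 22 (C2 configuration relaxed; PMB on O9).** C2 is not disconnected but released from control: 23 and 22 are accepted as mixtures of C2 epimers. This costs one Lewis-acid equilibration, which relies on the trans isomer being the more stable one. The PMB group is removed before that equilibration so that no 4-methoxybenzyl cation can form under BF3. The forward demands are a DDQ cleavage that spares the C2–H benzylic ether and an equilibration faster than Friedel–Crafts capture of the cation.

**22 ⇒ 21 ⇒ 20 (C2–H from C2–CO2R).** Adding a carboxyl group to C2 turns it into the carbon of a donor/acceptor carbene. The ester is 2,2,2-trichloroethyl rather than methyl, because a quaternary methyl ester would need hot hydroxide, which aryl silyl ethers do not survive. Zn unmasks the acid reductively, and the α-alkoxy-α-aryl acid 21 is a good substrate for radical hydrodecarboxylation.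

**20 ⇒ 13 + 17 (O1–C2 and C2–C3; key step).** Cutting both bonds to C2 removes the only aryl-bearing ring carbon. What remains is oxetane 13 with two stereocentres and achiral diazo ester 17. The neighbouring cuts (O1–C5 with C2–C3, or C3–C4 alone) lead to lactone or aldol intermediates that place a carbonyl next to C3 or C4; this cut never does. The forward reaction must form the ylide on the oxetane oxygen, migrate C3 rather than C5, and do so with retention.

**13 ⇒ 12 ⇒ 11 (O1–C5).** The oxetane is opened at the bond to its CH2 carbon, giving monotosylate 12 and diol 11. Closure at this bond touches no stereocentre. Closure at O1–C3 would need an inversion at C3 and the anti diol.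

**11 ⇒ 10 ⇒ 6 + 7 (C3–C4); 6 ⇒ 3 + 4; 3 ⇒ 1.** The syn-1,3-diol is the reduced form of Evans syn-aldol adduct 10. It comes from imide 6, made from silylated dihydroferulic acid 3 (from 1) and (R)-4-benzyl-2-oxazolidinone 4, and from aldehyde 7. The R auxiliary is required because the adduct must be 2R,3R. One aldol therefore sets both permanent stereocentres.

**17 ⇒ 16 ⇒ 15 ⇒ 14.** Diazo transfer, phenol silylation and esterification lead back to homosyringic acid 14.

## Roads not taken

**Alternative 1:** This road cuts O1–C2, C3–C4 and the C7'–aryl bond in one cascade. The alkoxide of prop-2-yn-1-ol A2 adds to arylidene malonate A1. The malonate anion then closes 5-exo-dig onto the alkyne activated by the arylpalladium iodide from A3, and reductive elimination gives benzylidene tetrahydrofuran A4. The catalyst is PdCl2(PPh3)2, reduced in the flask to zerovalent palladium.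
- Merits: it is the shortest way to the full carbon skeleton and clearly better than the chosen plan in step count and convergence.
- Weak points: A4 is racemic at C2 and no absolute control is on offer. C3 must be set by dealkoxycarbonylation and C4 by hydrogenation of the exocyclic alkene. Hydrogen should add to the face away from the C2 aryl group, which puts the C4 benzyl group cis to the aryl group, the opposite of the target. The acetal protecting groups call for acid at the end, next to the ionisable C2–O1 bond.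
- Comparison: the chosen plan is roughly twice as long, but it fixes C3 and C4 absolutely by an auxiliary aldol and lets C2 follow them.

**Alternative 2:** This road cuts C3–C9 and C4–C7'. A carbonyl ylide, released by CsF from chloro silyl ether A7 (made from aldehyde A5), adds across the alkene of butenolide A6 to give cis-fused cycloadduct A8. The extra ring is opened later at C7'–O and the lactone carbonyl becomes C5H2.
- Merits: addition anti to the syringyl group creates the C3/C4 cis pair and its trans relation to C2 in one kinetic step. This is better than the chosen plan, which needs a late equilibration at C2.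
- Weak points: A6 has an acidic benzylic γ-hydrogen and can racemise through its dienolate under the fluoride conditions. The unsymmetrical dipole must add with the right regiochemistry. The hydrogenolysis must cleave the C7'–O benzylic bond and spare the equally benzylic C2–O1 bond. The phenol pivalate must be exchanged before a ferulate ester can be present.
- Comparison: the chosen plan takes absolute configuration from a reliable auxiliary, has only one benzylic C–O bond at any stage, and never has to remove one phenol ester in the presence of another ester.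

**Alternative 3:** This road cuts O1–C5. β-Keto diester A9, whose C4 centre comes from the amino acid chiral pool, is reduced under dynamic kinetic resolution with RuCl(p-cymene)(TsDPEN), a divalent ruthenium complex, and HCO2H/Et3N. The new C2 hydroxyl lactonises to A10.
- Merits: C2 and C3 are set together by the catalyst, so no equilibration is needed. In this respect it is stronger than the chosen plan.
- Weak points: the catalyst must override a bulky, stereogenic α-substituent (double stereodifferentiation). C3 stays α to an ester for several steps. C5 must be reduced from lactone carbonyl to CH2 while the C9 ester is kept and then reduced separately. The benzylic lactone C2–O bond is prone to reductive cleavage.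
- Comparison: the step counts are similar. The chosen plan never places a carbonyl next to C3 or C4 after the aldol and needs no differentiation of two carboxyl-level carbons. It pays with the C2 equilibration of step 14.

Key step: step 10

Assumption: the locants O1, C2–C5, C9 and C7' of the target are used for all intermediates, and compounds 20–23 are carried as mixtures of C2 epimers because C2 is fixed only in step 14. Compounds 4, 7 and 14 are taken as purchasable.

## Route

Step 1
Reactants: 1 dihydroferulic acid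
Product: 3 3-[3-methoxy-4-(triisopropylsilyloxy)phenyl]propanoic acid, via bis-silylated silyl ester 2 (not isolated)
Conditions: TIPSCl, imidazole, DMF, rt; then K2CO3, MeOH–THF–H2O, rt; acidic work-up
Reagents that add atoms: chlorotriisopropylsilane, CC(C)[Si](Cl)(C(C)C)C(C)C
Why: Silylation of phenol and acid, then selective hydrolysis of the far more labile silyl ester by mild carbonate; triisopropylsilyl is chosen because the aryl ether must later survive the alkoxide of step 6.

Step 2
Reactants: 3 3-[3-methoxy-4-(triisopropylsilyloxy)phenyl]propanoic acid; 4 (R)-4-benzyl-2-oxazolidinone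
Product: 6 (R)-4-benzyl-3-{3-[3-methoxy-4-(triisopropylsilyloxy)phenyl]propanoyl}oxazolidin-2-one, via mixed pivalic anhydride 5 (not isolated)
Conditions: PivCl, Et3N, THF, −20 °C; then LiCl, 4, −20 °C to rt
Reagents that add atoms: none
Why: N-Acylation of the oxazolidinone through the mixed pivalic anhydride with LiCl/Et3N; the nucleophile attacks the less hindered carbonyl of 5.

Step 3
Reactants: 6 (R)-4-benzyl-3-{3-[3-methoxy-4-(triisopropylsilyloxy)phenyl]propanoyl}oxazolidin-2-one; 7 (4-methoxybenzyloxy)acetaldehyde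
Product: 10 (R)-4-benzyl-3-{(2R,3R)-3-hydroxy-4-(4-methoxybenzyloxy)-2-[3-methoxy-4-(triisopropylsilyloxy)benzyl]butanoyl}oxazolidin-2-one, via (Z)-boron enolate 8 (not isolated), via boron aldolate 9 (not isolated)
Conditions: n-Bu2BOTf, i-Pr2NEt, CH2Cl2, −78 to 0 °C; 7, −78 to 0 °C; then pH 7 buffer, MeOH, H2O2, 0 °C
Reagents that add atoms: none
Why: Evans syn-aldol reaction; the Z-boron enolate reacts through a closed Zimmerman–Traxler chair on the face opposite the auxiliary benzyl group, giving the 2R,3R syn adduct whose two centres become C4 and C3 of the target.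

Step 4
Reactants: 10 (R)-4-benzyl-3-{(2R,3R)-3-hydroxy-4-(4-methoxybenzyloxy)-2-[3-methoxy-4-(triisopropylsilyloxy)benzyl]butanoyl}oxazolidin-2-one
Product: 11 (2S,3R)-4-(4-methoxybenzyloxy)-2-[3-methoxy-4-(triisopropylsilyloxy)benzyl]butane-1,3-diol
Conditions: LiBH4, THF, MeOH (1 equiv), 0 °C to rt
Reagents that add atoms: none
Why: Reductive cleavage of the imide by LiBH4 releases the syn-1,3-diol without epimerisation or retro-aldol and returns the auxiliary; the descriptor at the former α-carbon changes only because the priorities change.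

Step 5
Reactants: 11 (2S,3R)-4-(4-methoxybenzyloxy)-2-[3-methoxy-4-(triisopropylsilyloxy)benzyl]butane-1,3-diol
Product: 12 (2S,3R)-3-hydroxy-4-(4-methoxybenzyloxy)-2-[3-methoxy-4-(triisopropylsilyloxy)benzyl]butyl 4-methylbenzenesulfonate
Conditions: TsCl, Et3N, 4-(dimethylamino)pyridine (cat.), CH2Cl2, 0 °C
Reagents that add atoms: 4-toluenesulfonyl chloride, Cc1ccc(S(=O)(=O)Cl)cc1
Why: Sulfonylation is selective for the unhindered primary hydroxyl over the doubly flanked secondary one; no stereocentre is touched.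

Step 6
Reactants: 12 (2S,3R)-3-hydroxy-4-(4-methoxybenzyloxy)-2-[3-methoxy-4-(triisopropylsilyloxy)benzyl]butyl 4-methylbenzenesulfonate
Product: 13 (2R,3S)-2-[(4-methoxybenzyloxy)methyl]-3-[3-methoxy-4-(triisopropylsilyloxy)benzyl]oxetane
Conditions: NaH, THF, 0 to 50 °C
Reagents that add atoms: none
Why: Intramolecular Williamson etherification (4-exo-tet) after deprotonation of the secondary hydroxyl; the new C–O bond forms at the CH2 carbon, so both stereocentres are retained and the syn diol gives the cis-disubstituted oxetane.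

Step 7
Reactants: 14 homosyringic acid
Product: 15 2,2,2-trichloroethyl (4-hydroxy-3,5-dimethoxyphenyl)acetate
Conditions: Cl3CCH2OH, TsOH·H2O (cat.), toluene, reflux, Dean–Stark
Reagents that add atoms: 2,2,2-trichloroethanol, OCC(Cl)(Cl)Cl
Why: Fischer esterification with azeotropic removal of water, under which the phenol does not esterify; the trichloroethyl ester is chosen because Zn removes it later without hydroxide.

Step 8
Reactants: 15 2,2,2-trichloroethyl (4-hydroxy-3,5-dimethoxyphenyl)acetate
Product: 16 2,2,2-trichloroethyl [3,5-dimethoxy-4-(triisopropylsilyloxy)phenyl]acetate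
Conditions: TIPSCl, imidazole, DMF, 40 °C
Reagents that add atoms: chlorotriisopropylsilane, CC(C)[Si](Cl)(C(C)C)C(C)C
Why: Silylation of the acidic, flanked syringyl phenol; the silyl ether is inert to the amidine base of step 9 and to the carbene of step 10.

Step 9
Reactants: 16 2,2,2-trichloroethyl [3,5-dimethoxy-4-(triisopropylsilyloxy)phenyl]acetate
Product: 17 2,2,2-trichloroethyl 2-diazo-2-[3,5-dimethoxy-4-(triisopropylsilyloxy)phenyl]acetate
Conditions: 4-acetamidobenzenesulfonyl azide, DBU, MeCN, 0 °C to rt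
Reagents that add atoms: 4-acetamidobenzenesulfonyl azide, CC(=O)Nc1ccc(S(=O)(=O)N=[N+]=[N-])cc1
Why: Regitz diazo transfer from the sulfonyl azide to the ester enolate of the arylacetate gives the donor/acceptor diazo ester.

Step 10
Reactants: 13 (2R,3S)-2-[(4-methoxybenzyloxy)methyl]-3-[3-methoxy-4-(triisopropylsilyloxy)benzyl]oxetane; 17 2,2,2-trichloroethyl 2-diazo-2-[3,5-dimethoxy-4-(triisopropylsilyloxy)phenyl]acetate
Product: 20 2,2,2-trichloroethyl (3R,4R)-2-[3,5-dimethoxy-4-(triisopropylsilyloxy)phenyl]-3-[(4-methoxybenzyloxy)methyl]-4-[3-methoxy-4-(triisopropylsilyloxy)benzyl]tetrahydrofuran-2-carboxylate (both C2 epimers), via carbene 18 (not isolated), via oxonium ylide 19 (not isolated)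
Conditions: 17 (excess, slow addition), CH2Cl2, blue LEDs (ca. 470 nm), rt, inert atmosphere
Reagents that add atoms: none
Why: Blue light expels N2 from 17, and the singlet aryl(alkoxycarbonyl)carbene 18 is captured by the most exposed and most Lewis-basic lone pair of 13, the oxetane oxygen, to give oxonium ylide 19 with O1–C2 in place. Ring strain then drives a Stevens [1,2]-shift: the O1–C3 bond breaks to a short-lived tethered radical pair that recombines at the ylide carbon and forms C2–C3; the closest known reaction type is the photochemical ring expansion of oxetanes to tetrahydrofurans with aryldiazoacetates. The five-membered ring therefore closes by 1,5-recombination within the ylide, as a four-to-five ring enlargement and not as a separate cyclisation. The new quaternary centre C2 forms without useful control, which is accepted because the carboxyl group is removed and C2 is reset in step 14. Chemoselectivity for the oxetane oxygen over the PMB ether oxygen, the benzylic C–H bonds and the arenes rests on the exposed lone pairs of the strained ether and on keeping the carbene concentration low by slow addition. Migration of C3 rather than C5 rests on C3 being the secondary carbon, with the longer and weaker bond to oxygen and the more stabilised radical. Retention at C3, and with it the C3/C4 cis relationship set by the aldol, rests on recombination in the tethered pair being faster than rotation or inversion.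

Step 11
Reactants: 20 2,2,2-trichloroethyl (3R,4R)-2-[3,5-dimethoxy-4-(triisopropylsilyloxy)phenyl]-3-[(4-methoxybenzyloxy)methyl]-4-[3-methoxy-4-(triisopropylsilyloxy)benzyl]tetrahydrofuran-2-carboxylate (both C2 epimers)
Product: 21 (3R,4R)-2-[3,5-dimethoxy-4-(triisopropylsilyloxy)phenyl]-3-[(4-methoxybenzyloxy)methyl]-4-[3-methoxy-4-(triisopropylsilyloxy)benzyl]tetrahydrofuran-2-carboxylic acid (both C2 epimers)
Conditions: Zn dust, AcOH, THF, rt
Reagents that add atoms: none
Why: Reductive β-elimination of the trichloroethyl ester by Zn frees the hindered tertiary acid regardless of steric shielding and leaves the silyl ethers, the PMB ether and the ring untouched.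

Step 12
Reactants: 21 (3R,4R)-2-[3,5-dimethoxy-4-(triisopropylsilyloxy)phenyl]-3-[(4-methoxybenzyloxy)methyl]-4-[3-methoxy-4-(triisopropylsilyloxy)benzyl]tetrahydrofuran-2-carboxylic acid (both C2 epimers)
Product: 22 (3R,4R)-2-[3,5-dimethoxy-4-(triisopropylsilyloxy)phenyl]-3-[(4-methoxybenzyloxy)methyl]-4-[3-methoxy-4-(triisopropylsilyloxy)benzyl]tetrahydrofuran (both C2 epimers)
Conditions: 9-mesityl-10-methylacridinium tetrafluoroborate (cat.), bis(4-chlorophenyl) disulfide (cat.), 2,6-lutidine, 1,2-dichloroethane, blue LEDs, rt, degassed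
Reagents that add atoms: none
Why: Acridinium photoredox hydrodecarboxylation: single-electron oxidation of the carboxylate, loss of CO2 and hydrogen-atom transfer from the arenethiol formed from the disulfide, a reaction for which α-oxy and arylacetic acids are the best substrates; hydrogen should arrive anti to the C3 substituent, so C2 is not yet correct and is reset in step 14.

Step 13
Reactants: 22 (3R,4R)-2-[3,5-dimethoxy-4-(triisopropylsilyloxy)phenyl]-3-[(4-methoxybenzyloxy)methyl]-4-[3-methoxy-4-(triisopropylsilyloxy)benzyl]tetrahydrofuran (both C2 epimers)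
Product: 23 {(3R,4R)-2-[3,5-dimethoxy-4-(triisopropylsilyloxy)phenyl]-4-[3-methoxy-4-(triisopropylsilyloxy)benzyl]tetrahydrofuran-3-yl}methanol (both C2 epimers)
Conditions: DDQ, CH2Cl2/pH 7 buffer, 0 °C
Reagents that add atoms: none
Why: Oxidative cleavage of the PMB ether by DDQ (hydride abstraction at the para-methoxybenzylic carbon, then hydrolysis); the C2–H bond should be spared because its ring carries only a silylated, doubly flanked para oxygen, a much poorer donor than the PMB methoxy group; the PMB group goes before step 14 so that no benzyl cation can form under Lewis acid.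

Step 14
Reactants: 23 {(3R,4R)-2-[3,5-dimethoxy-4-(triisopropylsilyloxy)phenyl]-4-[3-methoxy-4-(triisopropylsilyloxy)benzyl]tetrahydrofuran-3-yl}methanol (both C2 epimers)
Product: 24 {(2S,3R,4R)-2-[3,5-dimethoxy-4-(triisopropylsilyloxy)phenyl]-4-[3-methoxy-4-(triisopropylsilyloxy)benzyl]tetrahydrofuran-3-yl}methanol
Conditions: BF3·OEt2, CH2Cl2, −40 to 0 °C; Et3N quench
Reagents that add atoms: none
Why: Acid epimerisation of a 2-aryltetrahydrofuran: BF3 reversibly ionises the benzylic C2–O1 bond to a para-silyloxybenzyl cation held next to the O1 alkoxide, and repeated 5-exo reclosure funnels both epimers into the more stable isomer with the aryl group trans to the C3 and C4 substituents, which is 2S.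

Step 15
Reactants: 25 ferulic acid
Product: 27 (E)-3-[3-methoxy-4-(triisopropylsilyloxy)phenyl]prop-2-enoic acid, via bis-silylated ferulate 26 (not isolated)
Conditions: TIPSCl, imidazole, DMF, rt; then K2CO3, MeOH–THF–H2O, 0 °C to rt; acidic work-up
Reagents that add atoms: chlorotriisopropylsilane, CC(C)[Si](Cl)(C(C)C)C(C)C
Why: Same silylation and selective silyl ester hydrolysis as in step 1; the E-alkene is not affected.

Step 16
Reactants: 24 {(2S,3R,4R)-2-[3,5-dimethoxy-4-(triisopropylsilyloxy)phenyl]-4-[3-methoxy-4-(triisopropylsilyloxy)benzyl]tetrahydrofuran-3-yl}methanol; 27 (E)-3-[3-methoxy-4-(triisopropylsilyloxy)phenyl]prop-2-enoic acid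
Product: 28 {(2S,3R,4R)-2-[3,5-dimethoxy-4-(triisopropylsilyloxy)phenyl]-4-[3-methoxy-4-(triisopropylsilyloxy)benzyl]tetrahydrofuran-3-yl}methyl (E)-3-[3-methoxy-4-(triisopropylsilyloxy)phenyl]prop-2-enoate
Conditions: EDC·HCl, 4-(dimethylamino)pyridine, CH2Cl2, 0 °C to rt
Reagents that add atoms: none
Why: Steglich-type carbodiimide esterification of a primary alcohol with acyl transfer by the aminopyridine; no epimerisable or base-sensitive site is involved.

Step 17
Reactants: 28 {(2S,3R,4R)-2-[3,5-dimethoxy-4-(triisopropylsilyloxy)phenyl]-4-[3-methoxy-4-(triisopropylsilyloxy)benzyl]tetrahydrofuran-3-yl}methyl (E)-3-[3-methoxy-4-(triisopropylsilyloxy)phenyl]prop-2-enoate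
Product: 29 {(2S,3R,4R)-2-(4-hydroxy-3,5-dimethoxyphenyl)-4-(4-hydroxy-3-methoxybenzyl)tetrahydrofuran-3-yl}methyl (E)-3-(4-hydroxy-3-methoxyphenyl)prop-2-enoate (CNP0289934.1)
Conditions: n-Bu4NF, AcOH, THF, 0 °C
Reagents that add atoms: none
Why: Fluoride cleavage of the three aryl silyl ethers; acetic acid protonates the phenoxides as they form, so the cinnamate is not transesterified and the para-hydroxybenzylic C2–O1 bond is not opened to a quinone methide.

## Compound list

1 | dihydroferulic acid | COc1cc(CCC(=O)O)ccc1O | starting material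
2 | triisopropylsilyl 3-[3-methoxy-4-(triisopropylsilyloxy)phenyl]propanoate | COc1cc(CCC(=O)O[Si](C(C)C)(C(C)C)C(C)C)ccc1O[Si](C(C)C)(C(C)C)C(C)C | intermediate
3 | 3-[3-methoxy-4-(triisopropylsilyloxy)phenyl]propanoic acid | COc1cc(CCC(=O)O)ccc1O[Si](C(C)C)(C(C)C)C(C)C | intermediate
4 | (R)-4-benzyl-2-oxazolidinone | O=C1N[C@H](Cc2ccccc2)CO1 | starting material
5 | 3-[3-methoxy-4-(triisopropylsilyloxy)phenyl]propanoic pivalic anhydride | COc1cc(CCC(=O)OC(=O)C(C)(C)C)ccc1O[Si](C(C)C)(C(C)C)C(C)C | intermediate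
6 | (R)-4-benzyl-3-{3-[3-methoxy-4-(triisopropylsilyloxy)phenyl]propanoyl}oxazolidin-2-one | COc1cc(CCC(=O)N2C(=O)OC[C@H]2Cc2ccccc2)ccc1O[Si](C(C)C)(C(C)C)C(C)C | intermediate
7 | (4-methoxybenzyloxy)acetaldehyde | COc1ccc(COCC=O)cc1 | starting material
8 | (Z)-dibutylboron enolate of 6 | CCCCB(CCCC)O/C(=C\Cc1ccc(O[Si](C(C)C)(C(C)C)C(C)C)c(OC)c1)N1C(=O)OC[C@H]1Cc1ccccc1 | intermediate
9 | O-dibutylboryl aldolate of 10 | COc1ccc(COC[C@H](OB(CCCC)CCCC)[C@@H](Cc2ccc(O[Si](C(C)C)(C(C)C)C(C)C)c(OC)c2)C(=O)N2C(=O)OC[C@H]2Cc2ccccc2)cc1 | intermediate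
10 | (R)-4-benzyl-3-{(2R,3R)-3-hydroxy-4-(4-methoxybenzyloxy)-2-[3-methoxy-4-(triisopropylsilyloxy)benzyl]butanoyl}oxazolidin-2-one | COc1ccc(COC[C@H](O)[C@@H](Cc2ccc(O[Si](C(C)C)(C(C)C)C(C)C)c(OC)c2)C(=O)N2C(=O)OC[C@H]2Cc2ccccc2)cc1 | intermediate
11 | (2S,3R)-4-(4-methoxybenzyloxy)-2-[3-methoxy-4-(triisopropylsilyloxy)benzyl]butane-1,3-diol | COc1ccc(COC[C@H](O)[C@@H](Cc2ccc(O[Si](C(C)C)(C(C)C)C(C)C)c(OC)c2)CO)cc1 | intermediate
12 | (2S,3R)-3-hydroxy-4-(4-methoxybenzyloxy)-2-[3-methoxy-4-(triisopropylsilyloxy)benzyl]butyl 4-methylbenzenesulfonate | COc1ccc(COC[C@H](O)[C@@H](Cc2ccc(O[Si](C(C)C)(C(C)C)C(C)C)c(OC)c2)COS(=O)(=O)c2ccc(C)cc2)cc1 | intermediate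
13 | (2R,3S)-2-[(4-methoxybenzyloxy)methyl]-3-[3-methoxy-4-(triisopropylsilyloxy)benzyl]oxetane | COc1ccc(COC[C@H]2[C@@H](Cc3ccc(O[Si](C(C)C)(C(C)C)C(C)C)c(OC)c3)CO2)cc1 | intermediate
14 | homosyringic acid | COc1cc(CC(=O)O)cc(OC)c1O | starting material
15 | 2,2,2-trichloroethyl (4-hydroxy-3,5-dimethoxyphenyl)acetate | COc1cc(CC(=O)OCC(Cl)(Cl)Cl)cc(OC)c1O | intermediate
16 | 2,2,2-trichloroethyl [3,5-dimethoxy-4-(triisopropylsilyloxy)phenyl]acetate | COc1cc(CC(=O)OCC(Cl)(Cl)Cl)cc(OC)c1O[Si](C(C)C)(C(C)C)C(C)C | intermediate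
17 | 2,2,2-trichloroethyl 2-diazo-2-[3,5-dimethoxy-4-(triisopropylsilyloxy)phenyl]acetate | COc1cc(C(=[N+]=[N-])C(=O)OCC(Cl)(Cl)Cl)cc(OC)c1O[Si](C(C)C)(C(C)C)C(C)C | intermediate
18 | [3,5-dimethoxy-4-(triisopropylsilyloxy)phenyl][(2,2,2-trichloroethoxy)carbonyl]carbene | COc1cc([C]C(=O)OCC(Cl)(Cl)Cl)cc(OC)c1O[Si](C(C)C)(C(C)C)C(C)C | intermediate
19 | oxetane oxonium ylide from 13 and 18 | COc1ccc(COC[C@H]2[C@@H](Cc3ccc(O[Si](C(C)C)(C(C)C)C(C)C)c(OC)c3)C[O+]2[C-](C(=O)OCC(Cl)(Cl)Cl)c2cc(OC)c(O[Si](C(C)C)(C(C)C)C(C)C)c(OC)c2)cc1 | intermediate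
20 | 2,2,2-trichloroethyl (3R,4R)-2-[3,5-dimethoxy-4-(triisopropylsilyloxy)phenyl]-3-[(4-methoxybenzyloxy)methyl]-4-[3-methoxy-4-(triisopropylsilyloxy)benzyl]tetrahydrofuran-2-carboxylate (both C2 epimers) | COc1ccc(COC[C@H]2[C@@H](Cc3ccc(O[Si](C(C)C)(C(C)C)C(C)C)c(OC)c3)COC2(C(=O)OCC(Cl)(Cl)Cl)c2cc(OC)c(O[Si](C(C)C)(C(C)C)C(C)C)c(OC)c2)cc1 | intermediate
21 | (3R,4R)-2-[3,5-dimethoxy-4-(triisopropylsilyloxy)phenyl]-3-[(4-methoxybenzyloxy)methyl]-4-[3-methoxy-4-(triisopropylsilyloxy)benzyl]tetrahydrofuran-2-carboxylic acid (both C2 epimers) | COc1ccc(COC[C@H]2[C@@H](Cc3ccc(O[Si](C(C)C)(C(C)C)C(C)C)c(OC)c3)COC2(C(=O)O)c2cc(OC)c(O[Si](C(C)C)(C(C)C)C(C)C)c(OC)c2)cc1 | intermediate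
22 | (3R,4R)-2-[3,5-dimethoxy-4-(triisopropylsilyloxy)phenyl]-3-[(4-methoxybenzyloxy)methyl]-4-[3-methoxy-4-(triisopropylsilyloxy)benzyl]tetrahydrofuran (both C2 epimers) | COc1ccc(COC[C@H]2[C@@H](Cc3ccc(O[Si](C(C)C)(C(C)C)C(C)C)c(OC)c3)COC2c2cc(OC)c(O[Si](C(C)C)(C(C)C)C(C)C)c(OC)c2)cc1 | intermediate
23 | {(3R,4R)-2-[3,5-dimethoxy-4-(triisopropylsilyloxy)phenyl]-4-[3-methoxy-4-(triisopropylsilyloxy)benzyl]tetrahydrofuran-3-yl}methanol (both C2 epimers) | OC[C@H]1[C@@H](Cc2ccc(O[Si](C(C)C)(C(C)C)C(C)C)c(OC)c2)COC1c1cc(OC)c(O[Si](C(C)C)(C(C)C)C(C)C)c(OC)c1 | intermediate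
24 | {(2S,3R,4R)-2-[3,5-dimethoxy-4-(triisopropylsilyloxy)phenyl]-4-[3-methoxy-4-(triisopropylsilyloxy)benzyl]tetrahydrofuran-3-yl}methanol | OC[C@H]1[C@@H](Cc2ccc(O[Si](C(C)C)(C(C)C)C(C)C)c(OC)c2)CO[C@@H]1c1cc(OC)c(O[Si](C(C)C)(C(C)C)C(C)C)c(OC)c1 | intermediate
25 | ferulic acid | COc1cc(/C=C/C(=O)O)ccc1O | starting material
26 | triisopropylsilyl (E)-3-[3-methoxy-4-(triisopropylsilyloxy)phenyl]prop-2-enoate | COc1cc(/C=C/C(=O)O[Si](C(C)C)(C(C)C)C(C)C)ccc1O[Si](C(C)C)(C(C)C)C(C)C | intermediate
27 | (E)-3-[3-methoxy-4-(triisopropylsilyloxy)phenyl]prop-2-enoic acid | COc1cc(/C=C/C(=O)O)ccc1O[Si](C(C)C)(C(C)C)C(C)C | intermediate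
28 | {(2S,3R,4R)-2-[3,5-dimethoxy-4-(triisopropylsilyloxy)phenyl]-4-[3-methoxy-4-(triisopropylsilyloxy)benzyl]tetrahydrofuran-3-yl}methyl (E)-3-[3-methoxy-4-(triisopropylsilyloxy)phenyl]prop-2-enoate | COc1cc(/C=C/C(=O)OC[C@H]2[C@@H](Cc3ccc(O[Si](C(C)C)(C(C)C)C(C)C)c(OC)c3)CO[C@@H]2c2cc(OC)c(O[Si](C(C)C)(C(C)C)C(C)C)c(OC)c2)ccc1O[Si](C(C)C)(C(C)C)C(C)C | intermediate
29 | {(2S,3R,4R)-2-(4-hydroxy-3,5-dimethoxyphenyl)-4-(4-hydroxy-3-methoxybenzyl)tetrahydrofuran-3-yl}methyl (E)-3-(4-hydroxy-3-methoxyphenyl)prop-2-enoate | COc1cc(/C=C/C(=O)OC[C@H]2[C@@H](Cc3ccc(O)c(OC)c3)CO[C@@H]2c2cc(OC)c(O)c(OC)c2)ccc1O | target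

## Step count and risks

Total: 17 steps. Longest linear sequence: 13 steps (steps 1–6, 10–14, 16, 17). Steps 7–9 and step 15 are side branches.

**Step 10 (key step).**
- What may go wrong: the Stevens shift may lose regiocontrol, with C5 migrating instead of C3. The carbene may be diverted to the PMB ether, by ylide formation and benzyl shift or by insertion into its benzylic C–H bonds. The configuration at C3 may leak if the radical pair rotates before it recombines.
- Fallback: it sets out from acid 3, abandons the ring expansion and returns to the route at 24 through a lactone aldol sequence.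
  - Acid 3 is coupled through anhydride 5 with (S)-4-benzyl-2-oxazolidinone to give (S)-4-benzyl-3-{3-[3-methoxy-4-(triisopropylsilyloxy)phenyl]propanoyl}oxazolidin-2-one F1.
  - The sodium enolate of F1 (NaN(SiMe3)2, THF, −78 °C) is alkylated with tert-butyl bromoacetate on the face opposite the auxiliary benzyl group. This gives tert-butyl (R)-4-[(S)-4-benzyl-2-oxooxazolidin-3-yl]-3-[3-methoxy-4-(triisopropylsilyloxy)benzyl]-4-oxobutanoate F2.
  - LiBH4 reduces the imide to tert-butyl (R)-4-hydroxy-3-[3-methoxy-4-(triisopropylsilyloxy)benzyl]butanoate F3. Catalytic TsOH then closes it to (R)-4-[3-methoxy-4-(triisopropylsilyloxy)benzyl]dihydrofuran-2(3H)-one F4.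
  - Syringaldehyde is silylated (TIPSCl, imidazole) to 3,5-dimethoxy-4-(triisopropylsilyloxy)benzaldehyde F5.
  - The lithium enolate of F4 (LiN(i-Pr)2, THF, −78 °C) adds to F5 anti to the benzyl group. This gives (3S,4R)-3-{[3,5-dimethoxy-4-(triisopropylsilyloxy)phenyl](hydroxy)methyl}-4-[3-methoxy-4-(triisopropylsilyloxy)benzyl]dihydrofuran-2(3H)-one F6.
  - LiAlH4 reduces F6 to (2R,3R)-2-{[3,5-dimethoxy-4-(triisopropylsilyloxy)phenyl](hydroxy)methyl}-3-[3-methoxy-4-(triisopropylsilyloxy)benzyl]butane-1,4-diol F7.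
  - BF3·OEt2 in CH2Cl2 ionises the benzylic alcohol of F7, and the C5 hydroxyl closes the ring to 24 with the aryl group trans. The other primary hydroxyl could only form a four-membered ring.

**Step 14.**
- What may go wrong: during the repeated ionisations the benzylic cation may be captured irreversibly by C6' of the guaiacyl ring (Friedel–Crafts closure to an aryltetralin), or it may lose the proton at C3. Both processes drain material before equilibrium is reached.
- Fallback: it sets out from acid 21, sets C2 by a chelation-controlled reduction instead of a cation, and returns at 24.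
  - Oxidative decarboxylation of 21 with Pb(OAc)4 (tetravalent lead) and pyridine in benzene gives (3R,4R)-2-acetoxy-2-[3,5-dimethoxy-4-(triisopropylsilyloxy)phenyl]-3-[(4-methoxybenzyloxy)methyl]-4-[3-methoxy-4-(triisopropylsilyloxy)benzyl]tetrahydrofuran F8.
  - Mild aqueous hydrolysis of F8 gives (2R,3R)-1-[3,5-dimethoxy-4-(triisopropylsilyloxy)phenyl]-4-hydroxy-2-[(4-methoxybenzyloxy)methyl]-3-[3-methoxy-4-(triisopropylsilyloxy)benzyl]butan-1-one F9.
  - Zn(BH4)2 in ether at low temperature reduces F9 through a six-membered chelate between the ketone and the PMB ether oxygen, with hydride anti to the C4 branch. This gives (1S,2R,3R)-1-[3,5-dimethoxy-4-(triisopropylsilyloxy)phenyl]-2-[(4-methoxybenzyloxy)methyl]-3-[3-methoxy-4-(triisopropylsilyloxy)benzyl]butane-1,4-diol F10.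
  - Selective tosylation of the primary hydroxyl gives (2R,3R,4S)-4-[3,5-dimethoxy-4-(triisopropylsilyloxy)phenyl]-4-hydroxy-3-[(4-methoxybenzyloxy)methyl]-2-[3-methoxy-4-(triisopropylsilyloxy)benzyl]butyl 4-methylbenzenesulfonate F11.
  - NaH closes F11 at the CH2 carbon (5-exo-tet, C2 untouched) to (2S,3R,4R)-2-[3,5-dimethoxy-4-(triisopropylsilyloxy)phenyl]-3-[(4-methoxybenzyloxy)methyl]-4-[3-methoxy-4-(triisopropylsilyloxy)benzyl]tetrahydrofuran F12.
  - DDQ, as in step 13, converts F12 into 24.

**Step 12.**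
- What may go wrong: the excited acridinium may oxidise the electron-rich arenes or the PMB ether in competition with the carboxylate. The electron-rich C2 radical may be oxidised further to the oxocarbenium ion before hydrogen transfer.
- Fallback: it sets out from 21 and returns at 22 by Barton decarboxylation, which uses no strong photo-oxidant. Acid 21 is coupled (carbodiimide, 4-(dimethylamino)pyridine) with 2-mercaptopyridine N-oxide to give 2-thioxopyridin-1(2H)-yl (3R,4R)-2-[3,5-dimethoxy-4-(triisopropylsilyloxy)phenyl]-3-[(4-methoxybenzyloxy)methyl]-4-[3-methoxy-4-(triisopropylsilyloxy)benzyl]tetrahydrofuran-2-carboxylate F13. Visible-light photolysis of F13 with tert-butanethiol as hydrogen donor gives 22.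

**Step 13.**
- What may go wrong: DDQ may abstract hydride from C2–H (or from C7') in competition with the PMB position, which would open the ring to a ketone.
- Fallback: it sets out from 22 and returns directly at 24, replacing oxidation by acidolysis. Catalytic TfOH with 1,3-dimethoxybenzene as cation trap in CH2Cl2 removes the PMB group as a diarylmethane and equilibrates C2 in the same operation, so steps 13 and 14 merge and no new compound is made. This fallback shares the cation-leak risk described for step 14.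

## Further compounds

F1 | step 10 | (S)-4-benzyl-3-{3-[3-methoxy-4-(triisopropylsilyloxy)phenyl]propanoyl}oxazolidin-2-one | COc1cc(CCC(=O)N2C(=O)OC[C@@H]2Cc2ccccc2)ccc1O[Si](C(C)C)(C(C)C)C(C)C
F2 | step 10 | tert-butyl (R)-4-[(S)-4-benzyl-2-oxooxazolidin-3-yl]-3-[3-methoxy-4-(triisopropylsilyloxy)benzyl]-4-oxobutanoate | CC(C)(C)OC(=O)C[C@@H](Cc1ccc(O[Si](C(C)C)(C(C)C)C(C)C)c(OC)c1)C(=O)N1C(=O)OC[C@@H]1Cc1ccccc1
F3 | step 10 | tert-butyl (R)-4-hydroxy-3-[3-methoxy-4-(triisopropylsilyloxy)benzyl]butanoate | CC(C)(C)OC(=O)C[C@@H](Cc1ccc(O[Si](C(C)C)(C(C)C)C(C)C)c(OC)c1)CO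
F4 | step 10 | (R)-4-[3-methoxy-4-(triisopropylsilyloxy)benzyl]dihydrofuran-2(3H)-one | O=C1C[C@@H](Cc2ccc(O[Si](C(C)C)(C(C)C)C(C)C)c(OC)c2)CO1
F5 | step 10 | 3,5-dimethoxy-4-(triisopropylsilyloxy)benzaldehyde | COc1cc(C=O)cc(OC)c1O[Si](C(C)C)(C(C)C)C(C)C
F6 | step 10 | (3S,4R)-3-{[3,5-dimethoxy-4-(triisopropylsilyloxy)phenyl](hydroxy)methyl}-4-[3-methoxy-4-(triisopropylsilyloxy)benzyl]dihydrofuran-2(3H)-one (carbinol epimers) | O=C1[C@H](C(O)c2cc(OC)c(O[Si](C(C)C)(C(C)C)C(C)C)c(OC)c2)[C@@H](Cc2ccc(O[Si](C(C)C)(C(C)C)C(C)C)c(OC)c2)CO1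
F7 | step 10 | (2R,3R)-2-{[3,5-dimethoxy-4-(triisopropylsilyloxy)phenyl](hydroxy)methyl}-3-[3-methoxy-4-(triisopropylsilyloxy)benzyl]butane-1,4-diol (carbinol epimers) | OC[C@H](C(O)c1cc(OC)c(O[Si](C(C)C)(C(C)C)C(C)C)c(OC)c1)[C@@H](Cc1ccc(O[Si](C(C)C)(C(C)C)C(C)C)c(OC)c1)CO
F8 | step 14 | (3R,4R)-2-acetoxy-2-[3,5-dimethoxy-4-(triisopropylsilyloxy)phenyl]-3-[(4-methoxybenzyloxy)methyl]-4-[3-methoxy-4-(triisopropylsilyloxy)benzyl]tetrahydrofuran (C2 epimers) | COc1ccc(COC[C@H]2[C@@H](Cc3ccc(O[Si](C(C)C)(C(C)C)C(C)C)c(OC)c3)COC2(OC(C)=O)c2cc(OC)c(O[Si](C(C)C)(C(C)C)C(C)C)c(OC)c2)cc1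
F9 | step 14 | (2R,3R)-1-[3,5-dimethoxy-4-(triisopropylsilyloxy)phenyl]-4-hydroxy-2-[(4-methoxybenzyloxy)methyl]-3-[3-methoxy-4-(triisopropylsilyloxy)benzyl]butan-1-one | COc1ccc(COC[C@H](C(=O)c2cc(OC)c(O[Si](C(C)C)(C(C)C)C(C)C)c(OC)c2)[C@@H](Cc2ccc(O[Si](C(C)C)(C(C)C)C(C)C)c(OC)c2)CO)cc1
F10 | step 14 | (1S,2R,3R)-1-[3,5-dimethoxy-4-(triisopropylsilyloxy)phenyl]-2-[(4-methoxybenzyloxy)methyl]-3-[3-methoxy-4-(triisopropylsilyloxy)benzyl]butane-1,4-diol | COc1ccc(COC[C@H]([C@H](O)c2cc(OC)c(O[Si](C(C)C)(C(C)C)C(C)C)c(OC)c2)[C@@H](Cc2ccc(O[Si](C(C)C)(C(C)C)C(C)C)c(OC)c2)CO)cc1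
F11 | step 14 | (2R,3R,4S)-4-[3,5-dimethoxy-4-(triisopropylsilyloxy)phenyl]-4-hydroxy-3-[(4-methoxybenzyloxy)methyl]-2-[3-methoxy-4-(triisopropylsilyloxy)benzyl]butyl 4-methylbenzenesulfonate | COc1ccc(COC[C@H]([C@H](O)c2cc(OC)c(O[Si](C(C)C)(C(C)C)C(C)C)c(OC)c2)[C@@H](Cc2ccc(O[Si](C(C)C)(C(C)C)C(C)C)c(OC)c2)COS(=O)(=O)c2ccc(C)cc2)cc1
F12 | step 14 | (2S,3R,4R)-2-[3,5-dimethoxy-4-(triisopropylsilyloxy)phenyl]-3-[(4-methoxybenzyloxy)methyl]-4-[3-methoxy-4-(triisopropylsilyloxy)benzyl]tetrahydrofuran | COc1ccc(COC[C@H]2[C@@H](Cc3ccc(O[Si](C(C)C)(C(C)C)C(C)C)c(OC)c3)CO[C@@H]2c2cc(OC)c(O[Si](C(C)C)(C(C)C)C(C)C)c(OC)c2)cc1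
F13 | step 12 | 2-thioxopyridin-1(2H)-yl (3R,4R)-2-[3,5-dimethoxy-4-(triisopropylsilyloxy)phenyl]-3-[(4-methoxybenzyloxy)methyl]-4-[3-methoxy-4-(triisopropylsilyloxy)benzyl]tetrahydrofuran-2-carboxylate (C2 epimers) | COc1ccc(COC[C@H]2[C@@H](Cc3ccc(O[Si](C(C)C)(C(C)C)C(C)C)c(OC)c3)COC2(C(=O)ON2C=CC=CC2=S)c2cc(OC)c(O[Si](C(C)C)(C(C)C)C(C)C)c(OC)c2)cc1
F0 | step 13 | none | none
A1 | alternative 1 | diethyl 2-[3,5-dimethoxy-4-(methoxymethoxy)benzylidene]malonate | CCOC(=O)C(=Cc1cc(OC)c(OCOC)c(OC)c1)C(=O)OCC
A2 | alternative 1 | prop-2-yn-1-ol | C#CCO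
A3 | alternative 1 | 4-iodo-2-methoxy-1-(methoxymethoxy)benzene | COCOc1ccc(I)cc1OC
A4 | alternative 1 | diethyl (Z)-2-[3,5-dimethoxy-4-(methoxymethoxy)phenyl]-4-[3-methoxy-4-(methoxymethoxy)benzylidene]dihydrofuran-3,3(2H)-dicarboxylate (racemic) | CCOC(=O)C1(C(=O)OCC)C(c2cc(OC)c(OCOC)c(OC)c2)OC/C1=C\c1ccc(OCOC)c(OC)c1
A5 | alternative 2 | 4-(benzyloxy)-3-methoxybenzaldehyde | O=Cc1ccc(OCc2ccccc2)c(OC)c1
A6 | alternative 2 | (S)-5-[3,5-dimethoxy-4-(pivaloyloxy)phenyl]furan-2(5H)-one | O=C1O[C@H](c2cc(OC)c(OC(=O)C(C)(C)C)c(OC)c2)C=C1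
A7 | alternative 2 | chloro[4-(benzyloxy)-3-methoxyphenyl]methyl (trimethylsilyl)methyl ether | C[Si](C)(C)COC(Cl)c1ccc(OCc2ccccc2)c(OC)c1
A8 | alternative 2 | cis-fused furofuranone cycloadduct (mixture at the benzyloxyaryl carbon) | O=C1O[C@H](c2cc(OC)c(OC(=O)C(C)(C)C)c(OC)c2)[C@H]2COC(c3ccc(OCc4ccccc4)c(OC)c3)[C@@H]12
A9 | alternative 3 | 1-tert-butyl 4-methyl (3R)-2-[4-(tert-butyldimethylsilyloxy)-3,5-dimethoxybenzoyl]-3-[4-(tert-butyldimethylsilyloxy)-3-methoxybenzyl]butanedioate (C2 epimers) | CC(C)(C)OC(=O)C(C(=O)c1cc(OC)c(O[Si](C)(C)C(C)(C)C)c(OC)c1)[C@@H](Cc1ccc(O[Si](C)(C)C(C)(C)C)c(OC)c1)C(=O)OC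
A10 | alternative 3 | tert-butyl (2S,3S,4R)-2-[4-(tert-butyldimethylsilyloxy)-3,5-dimethoxyphenyl]-4-[4-(tert-butyldimethylsilyloxy)-3-methoxybenzyl]-5-oxotetrahydrofuran-3-carboxylate | CC(C)(C)OC(=O)[C@H]1[C@@H](Cc2ccc(O[Si](C)(C)C(C)(C)C)c(OC)c2)C(=O)O[C@@H]1c1cc(OC)c(O[Si](C)(C)C(C)(C)C)c(OC)c1
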